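Eudesmane numbering is used for every intermediate: C1–C4 and C15 belong to ring A, C5 and C10 are the fusion carbons, C6–C9 complete ring B, C14 sits on C10 and C11–C13 form the isopropyl group. β is the face of ring B that carries C14.

## The problem

Target 22 is the (E)-4-hydroxycinnamate of eudesm-3-en-6β-ol. It is a trans-fused decalin in which ring A holds the trisubstituted C3=C4 olefin and ring B carries four contiguous stereocentres: C10 (quaternary, β-methyl C14), C5 (α-hydrogen), C6 (β, axial acyloxy) and C7 (β, equatorial isopropyl). C10 cannot be corrected once it is made, so it has to be set with absolute control and then used to place the others. C6–O and C14 are 1,3-diaxial on the β face and can be tied together, and C5 lies between them. C7 is 1,4 to C10 across the ring, out of reach of any tether from C10, and needs its own source of control. The C3=C4 olefin has an allylic hydrogen at the ring fusion and moves into the tetrasubstituted C4=C5 position under acid. The axial C6 oxygen is hindered by C14, C4 and the isopropyl group and is prone to elimination. The cinnamate is a base-labile Michael acceptor with a free phenol, so the ester belongs at the very end. The enabling feature is that C5–C10 of ring B, with para substituents at C10 and C7, are the ring of 4-isopropylbenzoic acid, whose carboxyl carbon is C14. After Birch reduction–alkylation the two olefins C5=C6 and C8=C9 are enantiotopic and the carboxyl group on C10 is placed to lactonise onto C6. One lactonisation can therefore fix C10, C6 and C5 together.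

## Retrosynthesis

**Ester bond.** The C6–O acyl bond of 22 is cut first, through silyl ether 21, to eudesm-3-en-6β-ol 16 and the silyl-protected coumaric acid 19 (from p-coumaric acid 17). This keeps the cinnamate and the phenol out of all reductive, radical and strongly basic steps. The forward reaction must acylate a hindered axial alcohol.

**C14 and O6 as one group.** The 1,3-diaxial methyl/hydroxyl pair of 16 is taken back to lactol 14 and γ-lactone 13 (eudesm-3-en-14,6β-olide). A 6-ketone reduced by hydride would have to rely on facial preference; the lactone fixes the β configuration of O6 by ring constraint, and Wolff–Kishner reduction of the lactol returns methyl and hydroxyl in one operation.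

**Ring A at C3=C4.** Lactone 13 is opened by retro-metathesis to diene 12, which has an isopropenyl group on C5 and a butenyl chain on C10. The olefin can then only form between C3 and C4, which dehydration or isomerisation routes cannot guarantee. A direct C4–C5 closure with a tethered iodoalkene was set aside: the C5 radical it needs would have an easy 5-exo path onto that olefin. Diene 12 comes from aldehyde 9 by methylenation and 9 from acetal 8.

**C4–C5 bond.** The isopropenyl group of 8 is disconnected to secondary bromide 6 and 2-bromopropene 7, to be joined by nickel-catalysed reductive coupling. The bromide is neopentyl-like, cannot be displaced and has no anti hydrogen for elimination, so a radical process is the only practical use of it. The coupling must deliver carbon to the β face of C5.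

**Spectator olefin.** Bromide 6 comes from 5 by hydrogenation of C8=C9 while it is the only C=C in the molecule. This removes a homoallylic partner for the C5 radical and any later need to distinguish two ring olefins.

**Key disconnection.** The C6–O and C5–Br bonds of 5 are cut to give achiral diene acid 4. The precursor has no stereogenic centre and one ring. The forward bromolactonisation must choose between two enantiotopic olefins.

**Birch alkylation.** Acid 4 is cut at C10–C1 to 4-isopropylbenzoic acid 1 and 2-(2-bromoethyl)-1,3-dioxolane 2. An acetal chain is preferred to an iodoalkenyl chain. It survives lithium amide, it offers no second olefin to the bromine source in the key step, and it carries no radical acceptor into the C5 coupling.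

## Roads not taken

**Alternative 1: Diels–Alder annulation of ring B.** The cut is across C5–C6 and C9–C10. In the forward step Cu(OTf)2 with a tert-butyl bis(oxazoline) ligand would bind keto ester A1 in two-point fashion and add silyloxy diene A2 across C5=C10 to give the cis-fused adduct A3. Merits: it is convergent, it makes two C–C bonds and ring B at once, it sets C10 together with the C6 oxygen, and the C4 ketone in A3 gives the C3=C4 olefin cleanly through a kinetic enol triflate. In convergence and in speed to the bicyclic skeleton it is better than the chosen plan, which needs seven steps to reach both rings. Weak points: A1 is a tetrasubstituted, β-methyl dienophile and will be sluggish. The O6/C14 relationship rests on an endo preference. After the key step the ester on C5 must be removed and the ring fusion then set trans by protonation, and C7 must be set by a late hydrogenation. The chosen plan sets against this a covalent tether for O6/C14 and a ring fusion that is never epimerisable.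

**Alternative 2: transannular cyclisation of a germacradienol.** The cut is the C5–C10 bond across a ten-membered ring. Mild acid would protonate C1 of germacradienol A4, C5 would capture the C10 cation, and loss of H3 would give A5, which is identical with 16. Merits: one step makes both rings and sets C5 and C10 from the chair-like conformer in which the C7 substituent is equatorial. The endgame from A4 is shorter than anything the chosen plan offers. Weak points: A4 is a ten-membered (E,E)-diene with two stereocentres, hard to make and prone to Cope rearrangement on warming. Its C6 hydroxyl is allylic to C4=C5 and can ionise under the cyclisation conditions. The C4 cation can lose H3 or H15, or take up water, with nothing in the substrate to steer it. The chosen plan is longer, but it fixes the olefin position by construction and fixes each stereocentre by a defined event.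

**Alternative 3: acylium–ene closure of ring B at C6–C7.** SnCl4 would ionise acid chloride A6, the acylium carbon C6 would add to C7 of the side-chain olefin, and proton loss from the C11 cation would give dienone A7. Merits: it is short and classical, it installs the C6 carbonyl directly, and C7 is α to that ketone and can be equilibrated to the equatorial isomer. That last point is better than the chosen plan, in which C7 depends on the facial selectivity of an alkylation. Weak points: the C10 quaternary centre of A6 needs its own asymmetric synthesis. A7 is a conjugated C4=C5 enone, so the C3=C4 olefin and the C5 hydrogen would have to come from a contra-thermodynamic deconjugation. The isopropenyl group must later be hydrogenated beside the ring olefin. The chosen plan offsets its C7 risk with the kinetic rejection of the wrong diastereomer in the key step, and it never places a double bond at C5.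

Key step: step 2

Assumption: which pseudoenantiomer of the cinchona dimer gives the required lactone cannot be predicted with certainty for this 4-substituted substrate; the sense of induction is to be established on the first run, and the dimer that delivers 5 is the one used.

## Route

Step 1
Reactants: 1 4-isopropylbenzoic acid; 2 2-(2-bromoethyl)-1,3-dioxolane
Product: 4 cis-1-[2-(1,3-dioxolan-2-yl)ethyl]-4-isopropylcyclohexa-2,5-diene-1-carboxylic acid, via dilithium dienediolate 3 (not isolated)
Conditions: Li (3.2 equiv), NH3(l)/THF, −78 °C; then 2, −78 to −33 °C; NH4Cl; citric acid to pH 4, 0 °C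
Reagents that add atoms: none
Why: Birch reduction–alkylation of a benzoic acid: reduction and para protonation give dienediolate 3, which the primary bromide alkylates at C10. The electrophile should enter on the face away from the C7 isopropyl group across the near-planar ring, placing the chain trans and the carboxyl cis to isopropyl; any trans acid is removed in step 2.

Step 2
Reactants: 4 cis-1-[2-(1,3-dioxolan-2-yl)ethyl]-4-isopropylcyclohexa-2,5-diene-1-carboxylic acid
Product: 5 bridged bromo γ-lactone 8-bromo-1-[2-(1,3-dioxolan-2-yl)ethyl]-4-isopropyl-6-oxabicyclo[3.2.1]oct-2-en-7-one (14,6β-lactone; 5α-Br; 7β-isopropyl; C8=C9)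
Conditions: N-bromosuccinimide (1.1 equiv), (DHQ)2PHAL or (DHQD)2PHAL (hydroquinine or hydroquinidine 1,4-phthalazinediyl diether, 10 mol %, the pseudoenantiomer giving 5), CHCl3/hexane 1:1, −40 °C
Reagents that add atoms: N-bromosuccinimide, O=C1CCC(=O)N1Br
Why: This is a catalytic enantioselective desymmetrising bromolactonisation, the known reaction of 1-alkylcyclohexa-2,5-diene-1-carboxylic acids with N-bromosuccinimide and dimeric cinchona alkaloid ethers. The quinuclidine nitrogen pairs with the carboxylate and passes Br+ to one of the two enantiotopic olefins on the α face, opposite the carboxyl group; this choice alone makes C10 stereogenic and fixes it. The carboxylate oxygen then opens the bromonium ion at C6 in an anti sense, a formally 5-endo closure to the bridged γ-lactone. The 4-exo β-lactone, if it forms, is the kinetic product of this substrate class and is known to isomerise to the γ-lactone. C6–O must be β because the oxygen is delivered from C14, and C5–Br must be α because the addition is anti; C7 was fixed relative to C10 in step 1. The selectivity needed is between the two olefins and rests on the catalyst, and the substrate offers no other nucleophilic olefin because the dioxolane chain is inert to Br+. The trans acid from step 1 would have to place bromine and isopropyl 1,3-diaxial on the α face, so it should react far more slowly and be washed out as unreacted acid with bicarbonate.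

Step 3
Reactants: 5 bridged bromo γ-lactone
Product: 6 saturated bromo lactone 8-bromo-1-[2-(1,3-dioxolan-2-yl)ethyl]-4-isopropyl-6-oxabicyclo[3.2.1]octan-7-one
Conditions: H2 (1 atm), [Ir(cod)(PCy3)(py)]PF6 (5 mol %), CH2Cl2, rt
Reagents that add atoms: none
Why: Homogeneous hydrogenation of the only C=C in the molecule; the cationic iridium catalyst accepts hindered disubstituted olefins and should leave the secondary bromide, lactone and acetal alone. No stereocentre is created, and removing C8=C9 here takes away the homoallylic partner of the C5 radical in step 4.

Step 4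
Reactants: 6 saturated bromo lactone; 7 2-bromopropene
Product: 8 1-[2-(1,3-dioxolan-2-yl)ethyl]-4-isopropyl-8-(prop-1-en-2-yl)-6-oxabicyclo[3.2.1]octan-7-one (isopropenyl on C5β)
Conditions: NiBr2(dme) (10 mol %), 4,4′-di-tert-butyl-2,2′-bipyridine (10 mol %), Mn powder (3 equiv), DMA, 25 °C
Reagents that add atoms: none
Why: Nickel-catalysed reductive cross-electrophile coupling of an alkenyl bromide with a secondary alkyl bromide: halogen abstraction frees the C5 radical, the isopropenylnickel species captures it and reductive elimination forms C4–C5. The bulky nickel complex should bond on the equatorial β face, which is flanked only by the lactone oxygen and carbonyl, because the α face is screened by the axial hydrogens on C7 and C9. The β-acyloxy radical does not fragment, and the substrate holds no olefin for a competing ring closure.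

Step 5
Reactants: 8 isopropenyl lactone acetal
Product: 9 3-[7-oxo-4-isopropyl-8-(prop-1-en-2-yl)-6-oxabicyclo[3.2.1]octan-1-yl]propanal
Conditions: 1 M HCl, THF, rt
Reagents that add atoms: water, O
Why: Acid-catalysed hydrolysis of the dioxolane; the bridged lactone and the 1,1-disubstituted olefin should be stable to dilute acid at room temperature.

Step 6
Reactants: 9 lactone aldehyde; 10 methyltriphenylphosphonium bromide
Product: 12 1-(but-3-en-1-yl)-4-isopropyl-8-(prop-1-en-2-yl)-6-oxabicyclo[3.2.1]octan-7-one, via methylenetriphenylphosphorane 11 (not isolated)
Conditions: 10, KN(SiMe3)2, THF, 0 °C; then 9, −78 to 0 °C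
Reagents that add atoms: none
Why: Wittig methylenation of an unhindered aldehyde; the ylide should not attack the hindered lactone, and no stereocentre is epimerisable.

Step 7
Reactants: 12 diene lactone
Product: 13 eudesm-3-en-14,6β-olide
Conditions: second-generation Grubbs catalyst RuCl2(=CHPh)(PCy3)(H2IMes) (5 mol %), CH2Cl2, 40 °C
Reagents that add atoms: none
Why: Ring-closing metathesis of a monosubstituted and a 1,1-disubstituted olefin on adjacent, trans-diequatorial positions closes ring A as a trans-fused cyclohexene. The double bond can only form between C3 and C4, and ethene leaves.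

Step 8
Reactants: 13 eudesm-3-en-14,6β-olide
Product: 14 14,6β-epoxyeudesm-3-en-14-ol (lactol)
Conditions: iBu2AlH (1.2 equiv), CH2Cl2, −78 °C; aq. potassium sodium tartrate
Reagents that add atoms: none
Why: Partial reduction of a lactone to the lactol through an aluminium hemiacetal that is stable at low temperature; the olefin is untouched and the anomeric mixture is of no consequence.

Step 9
Reactants: 14 lactol
Product: 16 eudesm-3-en-6β-ol, via hydroxy hydrazone 15 (not isolated)
Conditions: N2H4·H2O, KOH, diethylene glycol, 130 °C then 200 °C
Reagents that add atoms: none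
Why: Wolff–Kishner reduction in the Huang-Minlon form: the lactol opens to the hydroxy aldehyde, whose hydrazone loses nitrogen to give the C14 methyl group and the free 6β-hydroxyl. The isolated olefin has no acidifying neighbour, and none of C5, C6, C7 or C10 can epimerise.

Step 10
Reactants: 17 (E)-4-hydroxycinnamic acid (p-coumaric acid)
Product: 19 (E)-3-[4-(tert-butyldimethylsilyloxy)phenyl]prop-2-enoic acid, via bis-silylated coumarate 18 (not isolated)
Conditions: TBSCl (2.3 equiv), imidazole, DMF, rt; then AcOH/THF/H2O 3:1:1, rt
Reagents that add atoms: tert-butyldimethylsilyl chloride, CC(C)(C)[Si](C)(C)Cl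
Why: Silylation of both acidic groups followed by selective hydrolysis of the labile silyl ester; the aryl silyl ether should survive the mildly acidic hydrolysis.

Step 11
Reactants: 16 eudesm-3-en-6β-ol; 19 silyl-protected coumaric acid
Product: 21 eudesm-3-en-6β-yl (E)-3-[4-(tert-butyldimethylsilyloxy)phenyl]prop-2-enoate, via mixed trichlorobenzoic anhydride 20 (not isolated)
Conditions: 2,4,6-trichlorobenzoyl chloride, Et3N, THF, rt; then 16, DMAP, toluene, 80 °C
Reagents that add atoms: none
Why: Yamaguchi esterification: the acylpyridinium ion formed from mixed anhydride 20 should acylate the hindered axial alcohol. Only the O–H bond reacts, so C6 keeps its configuration and the E olefin is retained.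

Step 12
Reactants: 21 silyl-protected ester
Product: 22 eudesm-3-en-6β-yl (E)-3-(4-hydroxyphenyl)prop-2-enoate
Conditions: Bu4NF, AcOH, THF, 0 °C
Reagents that add atoms: none
Why: Fluoride cleavage of the aryl silyl ether; acetic acid buffers the phenoxide so that the cinnamate should be neither cleaved nor isomerised.

## Compound list

1 | 4-isopropylbenzoic acid | CC(C)c1ccc(cc1)C(=O)O | starting material
2 | 2-(2-bromoethyl)-1,3-dioxolane | BrCCC1OCCO1 | starting material
3 | dilithium (4-isopropylcyclohexa-2,5-dien-1-ylidene)methanediolate | CC(C)C1C=CC(=C([O-])[O-])C=C1.[Li+].[Li+] | intermediate (not isolated)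
4 | 1-[2-(1,3-dioxolan-2-yl)ethyl]-4-isopropylcyclohexa-2,5-diene-1-carboxylic acid, carboxyl cis to isopropyl (achiral) | CC(C)[C@H]1C=C[C@@](CCC2OCCO2)(C(=O)O)C=C1 | intermediate
5 | 8-bromo-1-[2-(1,3-dioxolan-2-yl)ethyl]-4-isopropyl-6-oxabicyclo[3.2.1]oct-2-en-7-one; lactone C14(=O)–O–C6 on the β face, 5α-bromo, 7β-isopropyl, chain on C10α, C8=C9 | O=C1O[C@H]2[C@H](Br)[C@]1(CCC3OCCO3)C=C[C@H]2C(C)C | intermediate
6 | 8-bromo-1-[2-(1,3-dioxolan-2-yl)ethyl]-4-isopropyl-6-oxabicyclo[3.2.1]octan-7-one; same configuration as 5, C8–C9 saturated | O=C1O[C@H]2[C@H](Br)[C@]1(CCC3OCCO3)CC[C@H]2C(C)C | intermediate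
7 | 2-bromopropene | CC(Br)=C | starting material
8 | 1-[2-(1,3-dioxolan-2-yl)ethyl]-4-isopropyl-8-(prop-1-en-2-yl)-6-oxabicyclo[3.2.1]octan-7-one; isopropenyl on C5β (syn to the lactone bridge), 5α-H | O=C1O[C@H]2[C@@H](C(C)=C)[C@]1(CCC3OCCO3)CC[C@H]2C(C)C | intermediate
9 | 3-[7-oxo-4-isopropyl-8-(prop-1-en-2-yl)-6-oxabicyclo[3.2.1]octan-1-yl]propanal; configuration as 8 | O=C1O[C@H]2[C@@H](C(C)=C)[C@]1(CCC=O)CC[C@H]2C(C)C | intermediate
10 | methyltriphenylphosphonium bromide | C[P+](c1ccccc1)(c1ccccc1)c1ccccc1.[Br-] | starting material
11 | methylenetriphenylphosphorane | C=P(c1ccccc1)(c1ccccc1)c1ccccc1 | intermediate (not isolated)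
12 | 1-(but-3-en-1-yl)-4-isopropyl-8-(prop-1-en-2-yl)-6-oxabicyclo[3.2.1]octan-7-one; configuration as 8 | O=C1O[C@H]2[C@@H](C(C)=C)[C@]1(CCC=C)CC[C@H]2C(C)C | intermediate
13 | eudesm-3-en-14,6β-olide (trans-fused, 5α-H, 7β-isopropyl) | O=C1O[C@H]2[C@H]3C(C)=CCC[C@@]13CC[C@H]2C(C)C | intermediate
14 | 14,6β-epoxyeudesm-3-en-14-ol (lactol, both anomers) | OC1O[C@H]2[C@H]3C(C)=CCC[C@@]13CC[C@H]2C(C)C | intermediate
15 | 6β-hydroxyeudesm-3-en-14-al hydrazone | CC1=CCC[C@]2(C=NN)CC[C@@H](C(C)C)[C@@H](O)[C@@H]12 | intermediate (not isolated)
16 | eudesm-3-en-6β-ol; (1R,2S,4aR,8aR)-4a,8-dimethyl-2-(propan-2-yl)-1,2,3,4,4a,5,6,8a-octahydronaphthalen-1-ol | CC1=CCC[C@]2(C)CC[C@@H](C(C)C)[C@@H](O)[C@@H]12 | intermediate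
17 | (E)-4-hydroxycinnamic acid (p-coumaric acid) | O=C(O)/C=C/c1ccc(O)cc1 | starting material
18 | tert-butyldimethylsilyl (E)-3-[4-(tert-butyldimethylsilyloxy)phenyl]prop-2-enoate | CC(C)(C)[Si](C)(C)OC(=O)/C=C/c1ccc(O[Si](C)(C)C(C)(C)C)cc1 | intermediate (not isolated)
19 | (E)-3-[4-(tert-butyldimethylsilyloxy)phenyl]prop-2-enoic acid | O=C(O)/C=C/c1ccc(O[Si](C)(C)C(C)(C)C)cc1 | intermediate
20 | (E)-3-[4-(tert-butyldimethylsilyloxy)phenyl]prop-2-enoic 2,4,6-trichlorobenzoic anhydride | O=C(/C=C/c1ccc(O[Si](C)(C)C(C)(C)C)cc1)OC(=O)c1c(Cl)cc(Cl)cc1Cl | intermediate (not isolated)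
21 | eudesm-3-en-6β-yl (E)-3-[4-(tert-butyldimethylsilyloxy)phenyl]prop-2-enoate | CC1=CCC[C@]2(C)CC[C@@H](C(C)C)[C@@H](OC(=O)/C=C/c3ccc(O[Si](C)(C)C(C)(C)C)cc3)[C@@H]12 | intermediate
22 | eudesm-3-en-6β-yl (E)-3-(4-hydroxyphenyl)prop-2-enoate; (1R,2S,4aR,8aR)-4a,8-dimethyl-2-(propan-2-yl)-1,2,3,4,4a,5,6,8a-octahydronaphthalen-1-yl ester | CC1=CCC[C@]2(C)CC[C@@H](C(C)C)[C@@H](OC(=O)/C=C/c3ccc(O)cc3)[C@@H]12 | target

## Step count and risks

Total step count: 12. Longest linear sequence: 11 steps (steps 1 to 9, 11 and 12); step 10 is a one-step side branch.

**Step 2 (key step).** The catalyst may discriminate poorly between the two olefins, because the isopropyl group on C7 sits next to the carbon that receives oxygen and lies outside the usual substrate range. Closure may also be slow enough for 4-exo attack at C5 to compete. Fallback: setting out from 4, a non-selective bromolactonisation (N-bromosuccinimide, NaHCO3, CH2Cl2) would give 5 as the racemate, which is taken through steps 3 to 9 to racemic 16. Esterification with (S)-2-methoxy-2-phenylacetic acid (N,N′-dicyclohexylcarbodiimide, DMAP, CH2Cl2) gives two diastereomers, the (S)-O-methylmandelate of 16 F1 and the (S)-O-methylmandelate of the enantiomer of 16 F2, to be separated by chromatography. LiAlH4 (Et2O, 0 °C) on F1 returns 16, and the route continues at step 11.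

**Step 4.** Capture of the C5 radical may show poor facial selectivity, and an sp2 substituent offers no way to correct the centre afterwards. Coupling at this neopentyl-like position may also be slow, so that simple reduction of the bromide wins. Fallback: setting out from 6, nickel-catalysed reductive acylation with S-(pyridin-2-yl) ethanethioate (NiCl2(dme), 4,4′-di-tert-butyl-2,2′-bipyridine, Mn, DMA) would give the methyl ketone 8-acetyl-1-[2-(1,3-dioxolan-2-yl)ethyl]-4-isopropyl-6-oxabicyclo[3.2.1]octan-7-one F3. Its C5 hydrogen is α to the ketone, so DBU in toluene can equilibrate the centre to the equatorial β-acetyl isomer. 1 M HCl in THF then gives the keto aldehyde 3-[8-acetyl-7-oxo-4-isopropyl-6-oxabicyclo[3.2.1]octan-1-yl]propanal F4. Double methylenation (CH2Br2, Zn, TiCl4, THF) converts both carbonyl groups and rejoins the route at 12.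

**Step 1.** Lithium amide may eliminate HBr from the bromoacetal before alkylation, and facial selectivity in the alkylation may be modest. Fallback: setting out from 1, reduction (Li, NH3, THF) with a proton quench gives 4-isopropylcyclohexa-2,5-diene-1-carboxylic acid F5 as a cis/trans mixture, both of which converge on the same dianion. Deprotonation with LiN(iPr)2 (2.2 equiv, THF, −78 °C) in the absence of ammonia and amide, then addition of 2, returns to 4. Any trans acid that remains is still rejected in step 2.

**Step 9.** Hydrazone formation from the hindered neopentyl lactol may be incomplete, and the axial alkoxide may be lost by elimination at 200 °C. Fallback: setting out from 14, condensation with 4-methylbenzenesulfonohydrazide (MeOH, 50 °C) gives 6β-hydroxyeudesm-3-en-14-al tosylhydrazone F6. Catecholborane (CHCl3, 0 °C) followed by NaOAc·3H2O at reflux expels sulfinate and nitrogen and returns to 16 without strong base or high temperature.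

**Step 11.** Acylation of the axial alcohol, which is crowded by C14, C4 and the isopropyl group, may be so slow that the mixed anhydride decomposes or transfers its trichlorobenzoyl half. Fallback: setting out from 16, the small and reactive acryloyl chloride (Et3N, DMAP, CH2Cl2, 0 °C) gives eudesm-3-en-6β-yl acrylate F7. A Heck arylation with 4-iodophenol (Pd(OAc)2, P(o-tol)3, Et3N, DMF, 90 °C) then builds the E-cinnamate on the ester and arrives at 22 directly, bypassing 19 to 21.

## Further compounds

F1 | step 2 | eudesm-3-en-6β-yl (S)-2-methoxy-2-phenylacetate | CC1=CCC[C@]2(C)CC[C@@H](C(C)C)[C@@H](OC(=O)[C@@H](OC)c3ccccc3)[C@@H]12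
F2 | step 2 | (S)-2-methoxy-2-phenylacetate of the enantiomer of 16 | CC1=CCC[C@@]2(C)CC[C@H](C(C)C)[C@H](OC(=O)[C@@H](OC)c3ccccc3)[C@H]12
F3 | step 4 | 8-acetyl-1-[2-(1,3-dioxolan-2-yl)ethyl]-4-isopropyl-6-oxabicyclo[3.2.1]octan-7-one (acetyl on C5β) | O=C1O[C@H]2[C@@H](C(C)=O)[C@]1(CCC3OCCO3)CC[C@H]2C(C)C
F4 | step 4 | 3-[8-acetyl-7-oxo-4-isopropyl-6-oxabicyclo[3.2.1]octan-1-yl]propanal | O=C1O[C@H]2[C@@H](C(C)=O)[C@]1(CCC=O)CC[C@H]2C(C)C
F5 | step 1 | 4-isopropylcyclohexa-2,5-diene-1-carboxylic acid (cis/trans mixture) | CC(C)C1C=CC(C(=O)O)C=C1
F6 | step 9 | 6β-hydroxyeudesm-3-en-14-al 4-methylbenzenesulfonylhydrazone | CC1=CCC[C@]2(C=NNS(=O)(=O)c3ccc(C)cc3)CC[C@@H](C(C)C)[C@@H](O)[C@@H]12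
F7 | step 11 | eudesm-3-en-6β-yl prop-2-enoate | CC1=CCC[C@]2(C)CC[C@@H](C(C)C)[C@@H](OC(=O)C=C)[C@@H]12
A1 | alternative 1 | methyl 2-methyl-6-oxocyclohex-1-ene-1-carboxylate | COC(=O)C1=C(C)CCCC1=O
A2 | alternative 1 | (1E)-1-(tert-butyldimethylsilyloxy)-2-isopropylbuta-1,3-diene | C=C/C(=C/O[Si](C)(C)C(C)(C)C)C(C)C
A3 | alternative 1 | cis-fused 5-carbomethoxy-6-silyloxy-15-noreudesm-7-en-4-one | O=C1CCC[C@]2(C)CC=C(C(C)C)[C@@H](O[Si](C)(C)C(C)(C)C)[C@]12C(=O)OC
A4 | alternative 2 | (1(10)E,4E)-germacra-1(10),4-dien-6-ol with the C6 and C7 configuration of the target | C/C1=C\CC/C(C)=C/[C@H](O)[C@H](C(C)C)CC1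
A5 | alternative 2 | eudesm-3-en-6β-ol (identical with 16) | CC1=CCC[C@]2(C)CC[C@@H](C(C)C)[C@@H](O)[C@@H]12
A6 | alternative 3 | 2,6-dimethyl-6-(4-methylpent-3-en-1-yl)cyclohex-1-ene-1-carbonyl chloride | CC1=C(C(=O)Cl)[C@@](C)(CCC=C(C)C)CCC1
A7 | alternative 3 | eudesma-4,11-dien-6-one | CC1=C2C(=O)[C@H](C(C)=C)CC[C@@]2(C)CCC1
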